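**Retrosynthetic overview**

- The strategy rests on the benzo ring of the indole (C3a–C4–C5–C6–C7–C7a): with Br on C5 and C6 it is symmetric about the axis through the midpoints of C3a–C7a and C5–C6, and C3 carries the 2-aminopyrimidin-4-yl ring.
- Cutting N1–C7a and C3–C3a therefore gives 4,5-dibromobenzyne, whose two aryne carbons are equivalent, plus an N-tosyl α-amino ketone in which C3 is the carbonyl carbon on pyrimidine C4.
- The benzene and pyrimidine rings are bought; the five-membered ring is closed in the aryne annulation as a 3-hydroxyindoline and aromatised by dehydration.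
- The aryne precursor comes from 3,4-dibromophenol (iodination, O-silylation, retro-Brook/triflation); the ketone from 2-amino-4-chloropyrimidine (bis-PMB protection, Stille enol ether, NBS/water, sulfonamide displacement).
- End game: dehydration, acidolytic removal of the PMB groups while N-tosyl still shields the indole, then basic detosylation.

Key step: step 8

Remark: compound 17 forms as a racemate; its only stereocenter (C3) is removed in step 9 and the target is achiral, so no stereocontrol is planned. Silyl ether 3 is moisture-sensitive and is carried into step 3 without purification.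

**Route**

Step 1
Reactants: 1 3,4-dibromophenol
Product: 2 4,5-dibromo-2-iodophenol
Conditions: NIS (1.0 equiv), TsOH·H2O (cat.), MeCN, 0 °C to rt
Reagents that add atoms: N-iodosuccinimide, O=C1CCC(=O)N1I
Why: Electrophilic aromatic iodination; the hydroxyl directs ortho/para, para is blocked by Br, and of the two ortho carbons the one flanked by Br is hindered, so iodine should enter the open ortho position.

Step 2
Reactants: 2 4,5-dibromo-2-iodophenol
Product: 3 (4,5-dibromo-2-iodophenoxy)trimethylsilane
Conditions: HMDS, THF, 70 °C; evaporate, use crude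
Reagents that add atoms: hexamethyldisilazane, C[Si](C)(C)N[Si](C)(C)C
Why: O-silylation of a phenol by silyl transfer from HMDS, driven by loss of ammonia and needing no base or aqueous work-up.

Step 3
Reactants: 3 (4,5-dibromo-2-iodophenoxy)trimethylsilane
Product: 6 4,5-dibromo-2-(trimethylsilyl)phenyl trifluoromethanesulfonate, via ortho-lithiated silyl ether 4 (not isolated), via lithium 2-silylphenoxide 5 (not isolated)
Conditions: n-BuLi (1.05 equiv), THF, −100 °C; then Tf2O, −100 to −78 °C
Reagents that add atoms: trifluoromethanesulfonic anhydride, O=S(=O)(OS(=O)(=O)C(F)(F)F)C(F)(F)F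
Why: Iodine–lithium exchange is far faster than bromine–lithium exchange at −100 °C, the aryllithium (no Br ortho to it, so no LiBr loss) undergoes the anionic retro-Brook 1,3-shift of silicon from O to C, and the resulting phenoxide is O-triflated in the same flask.

Step 4
Reactants: 7 2-amino-4-chloropyrimidine; 8 4-methoxybenzyl chloride
Product: 9 4-chloro-N,N-bis(4-methoxybenzyl)pyrimidin-2-amine
Conditions: 8 (2.3 equiv), NaH (2.5 equiv, added last in portions), DMF, 0 °C to rt
Reagents that add atoms: none
Why: Double N-alkylation of the exocyclic amide anion with a reactive benzylic chloride; having the chloride present before the base lets alkylation outrun SNAr self-condensation at C4.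

Step 5
Reactants: 9 4-chloro-N,N-bis(4-methoxybenzyl)pyrimidin-2-amine; 10 tributyl(1-ethoxyvinyl)stannane
Product: 11 4-(1-ethoxyvinyl)-N,N-bis(4-methoxybenzyl)pyrimidin-2-amine
Conditions: PdCl2(PPh3)2 (5 mol%), toluene, 100 °C; aq. KF work-up
Reagents that add atoms: none
Why: Stille coupling at the activated C4–Cl bond of the pyrimidine; the non-acidic work-up keeps the enol ether for the next step.

Step 6
Reactants: 11 4-(1-ethoxyvinyl)-N,N-bis(4-methoxybenzyl)pyrimidin-2-amine
Product: 12 1-[2-(bis(4-methoxybenzyl)amino)pyrimidin-4-yl]-2-bromoethan-1-one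
Conditions: NBS (1.0 equiv), THF/H2O 3:1, 0 °C
Reagents that add atoms: N-bromosuccinimide, O=C1CCC(=O)N1Br; water, O
Why: Bromination of the enol ether followed by hydrolysis of the bromo-oxocarbenium ion gives the α-bromo ketone directly; the enol ether is far more nucleophilic than the anisole rings or pyrimidine C5, which a direct ketone bromination would endanger.

Step 7
Reactants: 12 1-[2-(bis(4-methoxybenzyl)amino)pyrimidin-4-yl]-2-bromoethan-1-one; 13 p-toluenesulfonamide
Product: 14 N-[2-(2-(bis(4-methoxybenzyl)amino)pyrimidin-4-yl)-2-oxoethyl]-4-methylbenzenesulfonamide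
Conditions: 13 (3 equiv), K2CO3, acetone, 0 °C to rt
Reagents that add atoms: none
Why: SN2 displacement of an activated α-halo ketone by the sulfonamide anion; the excess of sulfonamide is meant to suppress a second alkylation.

Step 8
Reactants: 6 4,5-dibromo-2-(trimethylsilyl)phenyl trifluoromethanesulfonate; 14 N-[2-(2-(bis(4-methoxybenzyl)amino)pyrimidin-4-yl)-2-oxoethyl]-4-methylbenzenesulfonamide
Product: 17 3-[2-(bis(4-methoxybenzyl)amino)pyrimidin-4-yl]-5,6-dibromo-1-tosylindolin-3-ol (racemic), via 4,5-dibromobenzyne 15 (not isolated), via cesium aryl anion 16 (not isolated)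
Conditions: CsF (3 equiv), MeCN, rt; 6 (1.5 equiv) added slowly
Reagents that add atoms: none
Why: Fluoride attacks silicon and triflate leaves in a 1,2-elimination to give aryne 15; the fluoride-activated sulfonamide nitrogen of 14 adds to it (N1–C7a), and the ortho aryl anion 16 attacks the ketone (C3–C3a), the alkoxide then taking up the proton that nitrogen gave away. The closest known reaction type is the fluoride-induced aryne annulation of N-sulfonyl α-amino ketones to 3-hydroxyindolines (N-arylation followed by intramolecular carbonyl addition). The five-membered ring closes by 5-exo-trig attack of the aryl carbanion on the carbonyl. The new stereocenter C3 is formed without control, as a racemate, which is of no consequence because step 9 removes it. The step needs N-arylation rather than enolate C-arylation and ring closure rather than protonation of 16: the sulfonamide N–H is the most acidic site, the ketone on pyrimidine C4 is strongly electrophilic and sits in reach of the anion, and the medium is aprotic. No regiochemical question arises because 15 is symmetric about the axis through its triple bond, and fluoride leaves the C–Br bonds alone.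

Step 9
Reactants: 17 3-[2-(bis(4-methoxybenzyl)amino)pyrimidin-4-yl]-5,6-dibromo-1-tosylindolin-3-ol
Product: 18 4-(5,6-dibromo-1-tosyl-1H-indol-3-yl)-N,N-bis(4-methoxybenzyl)pyrimidin-2-amine
Conditions: SOCl2, pyridine, CH2Cl2, 0 °C to rt
Reagents that add atoms: none
Why: Dehydration of a tertiary alcohol through its chlorosulfite with pyridine-mediated elimination of a C2 hydrogen, driven by aromatisation to the indole and avoiding a C3 cation next to a protonated pyrimidine.

Step 10
Reactants: 18 4-(5,6-dibromo-1-tosyl-1H-indol-3-yl)-N,N-bis(4-methoxybenzyl)pyrimidin-2-amine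
Product: 19 4-(5,6-dibromo-1-tosyl-1H-indol-3-yl)pyrimidin-2-amine
Conditions: TFA, anisole, 70 °C; then aq. NaHCO3
Reagents that add atoms: none
Why: Acidolytic N-debenzylation, each 4-methoxybenzyl cation being trapped by anisole in a Friedel–Crafts alkylation; the N-tosyl group is kept here so that the indole is too electron-poor to be benzylated.

Step 11
Reactants: 19 4-(5,6-dibromo-1-tosyl-1H-indol-3-yl)pyrimidin-2-amine
Product: 20 Meridianin F, 4-(5,6-dibromo-1H-indol-3-yl)pyrimidin-2-amine
Conditions: NaOH, MeOH/THF/H2O, 60 °C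
Reagents that add atoms: none
Why: Nucleophilic cleavage of the N-sulfonyl indole by hydroxide at sulfur, eased by the 3-pyrimidinyl group and the two bromines, which make the indolide a good leaving group.

**Compound list**

1 | 3,4-dibromophenol | Oc1ccc(Br)c(Br)c1 | starting material
2 | 4,5-dibromo-2-iodophenol | Oc1cc(Br)c(Br)cc1I | intermediate
3 | (4,5-dibromo-2-iodophenoxy)trimethylsilane | C[Si](C)(C)Oc1cc(Br)c(Br)cc1I | intermediate
4 | (4,5-dibromo-2-lithiophenoxy)trimethylsilane | C[Si](C)(C)Oc1cc(Br)c(Br)cc1[Li] | intermediate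
5 | lithium 4,5-dibromo-2-(trimethylsilyl)phenoxide | C[Si](C)(C)c1cc(Br)c(Br)cc1[O-].[Li+] | intermediate
6 | 4,5-dibromo-2-(trimethylsilyl)phenyl trifluoromethanesulfonate | C[Si](C)(C)c1cc(Br)c(Br)cc1OS(=O)(=O)C(F)(F)F | intermediate
7 | 2-amino-4-chloropyrimidine | Nc1nccc(Cl)n1 | starting material
8 | 4-methoxybenzyl chloride | COc1ccc(CCl)cc1 | starting material
9 | 4-chloro-N,N-bis(4-methoxybenzyl)pyrimidin-2-amine | COc1ccc(CN(Cc2ccc(OC)cc2)c2nccc(Cl)n2)cc1 | intermediate
10 | tributyl(1-ethoxyvinyl)stannane | CCCC[Sn](CCCC)(CCCC)C(=C)OCC | starting material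
11 | 4-(1-ethoxyvinyl)-N,N-bis(4-methoxybenzyl)pyrimidin-2-amine | COc1ccc(CN(Cc2ccc(OC)cc2)c2nccc(C(=C)OCC)n2)cc1 | intermediate
12 | 1-[2-(bis(4-methoxybenzyl)amino)pyrimidin-4-yl]-2-bromoethan-1-one | COc1ccc(CN(Cc2ccc(OC)cc2)c2nccc(C(=O)CBr)n2)cc1 | intermediate
13 | p-toluenesulfonamide | Cc1ccc(S(N)(=O)=O)cc1 | starting material
14 | N-[2-(2-(bis(4-methoxybenzyl)amino)pyrimidin-4-yl)-2-oxoethyl]-4-methylbenzenesulfonamide | COc1ccc(CN(Cc2ccc(OC)cc2)c2nccc(C(=O)CNS(=O)(=O)c3ccc(C)cc3)n2)cc1 | intermediate
15 | 4,5-dibromobenzyne (1,2-dibromo-4,5-didehydrobenzene) | BrC1=CC#CC=C1Br | intermediate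
16 | cesium salt of the ortho aryl anion formed by N-arylation of 14 | COc1ccc(CN(Cc2ccc(OC)cc2)c2nccc(C(=O)CN(c3cc(Br)c(Br)c[c-]3)S(=O)(=O)c3ccc(C)cc3)n2)cc1.[Cs+] | intermediate
17 | 3-[2-(bis(4-methoxybenzyl)amino)pyrimidin-4-yl]-5,6-dibromo-1-tosylindolin-3-ol (racemic, one enantiomer drawn) | COc1ccc(CN(Cc2ccc(OC)cc2)c2nccc([C@@]3(O)CN(S(=O)(=O)c4ccc(C)cc4)c4cc(Br)c(Br)cc43)n2)cc1 | intermediate
18 | 4-(5,6-dibromo-1-tosyl-1H-indol-3-yl)-N,N-bis(4-methoxybenzyl)pyrimidin-2-amine | COc1ccc(CN(Cc2ccc(OC)cc2)c2nccc(-c3cn(S(=O)(=O)c4ccc(C)cc4)c4cc(Br)c(Br)cc34)n2)cc1 | intermediate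
19 | 4-(5,6-dibromo-1-tosyl-1H-indol-3-yl)pyrimidin-2-amine | Cc1ccc(S(=O)(=O)n2cc(-c3ccnc(N)n3)c3cc(Br)c(Br)cc32)cc1 | intermediate
20 | Meridianin F, 4-(5,6-dibromo-1H-indol-3-yl)pyrimidin-2-amine | Nc1nccc(-c2c[nH]c3cc(Br)c(Br)cc23)n1 | target

**Step count**

Total: 11 steps. Longest linear sequence: 8 steps (steps 4 to 11, from 2-amino-4-chloropyrimidine 7). The aryne-precursor branch (steps 1 to 3) joins at step 8.

**Steps most likely to fail, with fallbacks**

Step 8. The aryl anion may be protonated before it reaches the carbonyl, or the aryne may be intercepted by the enolate of 14 or by a ring nitrogen, which would divert material to open-chain N-aryl or C-aryl products. The fallback sets out from bromo ketone 12 and comes back at 17: the N1–C7a bond is bought as an aniline and C3–C3a is made by a chromium-mediated addition. Commercial 3,4-dibromoaniline (Nc1ccc(Br)c(Br)c1) would be iodinated at its open ortho position (NIS, AcOH) to 4,5-dibromo-2-iodoaniline F1 and tosylated (TsCl, pyridine) to N-(4,5-dibromo-2-iodophenyl)-4-methylbenzenesulfonamide F2. F2 would be N-alkylated with 12 (K2CO3, DMF, 0 °C) to N-[2-(2-(bis(4-methoxybenzyl)amino)pyrimidin-4-yl)-2-oxoethyl]-N-(4,5-dibromo-2-iodophenyl)-4-methylbenzenesulfonamide F3. An intramolecular Nozaki–Hiyama–Kishi addition (CrCl2 in excess, that is divalent chromium, with catalytic NiCl2, DMF, rt) should then engage the C–I bond in preference to the C–Br bonds and close the five-membered ring onto the ketone to give 17.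

Step 7. The product sulfonamide is more acidic than p-toluenesulfonamide, so a second alkylation by 12, or base-induced self-condensation of the bromo ketone, may consume material. The fallback sets out from 12 and comes back at 14 and uses a nucleophile that can be alkylated only once. Compound 12 would be treated with tert-butyl tosylcarbamate (Cc1ccc(S(=O)(=O)NC(=O)OC(C)(C)C)cc1; K2CO3, DMF, rt) to give tert-butyl N-[2-(2-(bis(4-methoxybenzyl)amino)pyrimidin-4-yl)-2-oxoethyl]-N-tosylcarbamate F4. The Boc group would then be removed with TFA/CH2Cl2 1:4 at 0 °C, conditions the bis-PMB amine should withstand, to give 14.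

Step 3. Bromine–lithium exchange may compete with iodine–lithium exchange, or the aryllithium may scramble among the halogen positions before the silyl shift. The fallback sets out from iodophenol 2 and comes back at 6, replacing the lithium-based silyl migration by a magnesium-based intermolecular C-silylation. Compound 2 would be deprotonated with MeMgCl in THF containing LiCl at −30 °C, and the C–I bond exchanged selectively with i-PrMgCl. A quench with excess Me3SiCl should give [4,5-dibromo-2-(trimethylsilyl)phenoxy]trimethylsilane F5, whose O-silyl group is cleaved on mild aqueous acidic work-up to give 4,5-dibromo-2-(trimethylsilyl)phenol F6. Triflation (Tf2O, pyridine, CH2Cl2, 0 °C) would then give 6.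

**Further compounds**

F1 | step 8 | 4,5-dibromo-2-iodoaniline | Nc1cc(Br)c(Br)cc1I
F2 | step 8 | N-(4,5-dibromo-2-iodophenyl)-4-methylbenzenesulfonamide | Cc1ccc(S(=O)(=O)Nc2cc(Br)c(Br)cc2I)cc1
F3 | step 8 | N-[2-(2-(bis(4-methoxybenzyl)amino)pyrimidin-4-yl)-2-oxoethyl]-N-(4,5-dibromo-2-iodophenyl)-4-methylbenzenesulfonamide | COc1ccc(CN(Cc2ccc(OC)cc2)c2nccc(C(=O)CN(c3cc(Br)c(Br)cc3I)S(=O)(=O)c3ccc(C)cc3)n2)cc1
F4 | step 7 | tert-butyl N-[2-(2-(bis(4-methoxybenzyl)amino)pyrimidin-4-yl)-2-oxoethyl]-N-tosylcarbamate | COc1ccc(CN(Cc2ccc(OC)cc2)c2nccc(C(=O)CN(C(=O)OC(C)(C)C)S(=O)(=O)c3ccc(C)cc3)n2)cc1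
F5 | step 3 | [4,5-dibromo-2-(trimethylsilyl)phenoxy]trimethylsilane | C[Si](C)(C)Oc1cc(Br)c(Br)cc1[Si](C)(C)C
F6 | step 3 | 4,5-dibromo-2-(trimethylsilyl)phenol | C[Si](C)(C)c1cc(Br)c(Br)cc1O
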